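## Structural features

The target is an achiral 2-arylbenzofuran with no stereocentre and no stereogenic double bond. Ring A (C3a, C4, C5, C6, C7, C7a) is a phloroglucinol: its three oxygens are 4-OH, 6-OH and the furan oxygen O1 on C7a, C5 is its only C–H, and C7 carries a 1,1-dimethylallyl (2-methylbut-3-en-2-yl) group whose quaternary carbon sits between O1 and 6-OH. Ring B (O1, C2, C3) is the furan; C3 is unsubstituted and C2 is bonded to C5' of a 2,2-dimethylchroman. Ring C (the chroman arene) is a resorcinol (7'-OH and the pyran oxygen on C8a'), and the ring D methylene C4' on C4a' is ortho to the biaryl bond, so the prenyl-derived chain lies between the aryl group and one oxygen, not between the two oxygens. Fragile points are the free 1,1-dimethylallyl group next to 6-OH (acid closes it to a 2,3,3-trimethyldihydrofuran, and it rules out hydrogenolysis and BBr3-type ether cleavage late in the route), the air-sensitive triphenol, and the nucleophilic carbons C3 and C5. The real difficulty is regiochemical: on ring A the quaternary group must go to C7 and the furan must fuse at C3a/C7a although C5, between two oxygens, is the most reactive carbon; on ring C the chain must go to C4a'. The key step exploits the fact that both carbons ortho to O1 carry carbon substituents (C7 the quaternary carbon, C3a the furan carbon C3), so each C–C bond can be delivered from O1 itself by a [3,3] shift, the second one through a temporary O1–N bond that is absent from the target.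

## Logic of the disconnections

**22 from 21.** The three phenolic O–H bonds (O4, O6, O7') are exchanged for O–Si bonds. Silyl ethers are chosen because fluoride removes them without acid, hydrogen or Lewis acid, all of which the 1,1-dimethylallyl group forbids. The forward step only needs buffered fluoride and exclusion of air.

**21 from 17 (key disconnection).** The bonds C3–C3a and O1–C2 of ring B are cut and a bond foreign to the target, O1–N, is added, so the benzofuran becomes an O-aryl ketoxime ether. Ring B disappears, C3a needs no halogen or other handle, and the molecule separates at a C=N bond into two arenes of similar size. The forward [3,3] shift must find exactly one open carbon ortho to O1; this is guaranteed because the other ortho carbon (C7) is already quaternary-substituted.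

**17 from 9 and 16.** The C=N bond is cut, giving an aryloxyamine and a methyl ketone. Only the methyl side of 16 has α-hydrogens, so the later ene-hydroxylamine can form in one direction only. The forward condensation must tolerate an ortho-substituted ketone and a weakly nucleophilic nitrogen.

**9 from 6 and 8.** The O1–N bond is cut back to the free phenol. The phenol oxygen of 6 is the only unprotected oxygen of ring A, so the nitrogen can be placed nowhere else. The demand is O- rather than C-amination of a hindered, electron-rich phenoxide.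

**6 from 4.** The bond from C7 to the quaternary carbon is cut and reconnected as an O1–CH2 bond (retro-Claisen). Because 4 has a mirror plane through C1 and C4 of its benzene ring, its two ortho carbons are identical and the shift has no regiochemical choice. The rearrangement also unmasks exactly the oxygen that becomes O1. The forward step must stop at the ortho product, without a further shift to the para carbon.

**4 from 2 and 3; 2 from 1.** The allylic C–O bond and two O–Si bonds are cut, which leads to a symmetric commercial triol. The only demand is a neutral etherification that spares aryl silyl ethers.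

**16 from 15, 13, 11, 12 and 10.** The ring D C3'=C4' unsaturation is added back (15), then C4a'–C4' is cut and reconnected as a propargylic C–O bond (13). This traces ring D to a propargyl Claisen/electrocyclisation cascade on a mono-silylated commercial dihydroxy ketone (11 from 10) and a commercial propargyl chloride (12). The acetyl group, needed anyway for the oxime, serves as the regiochemical director. The demand is that the shift goes to the carbon between the ether oxygen and the acetyl group.

**8 from 7.** The aminating agent is released from its commercial, storable hydroximate precursor immediately before use.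

## Other disconnections considered

**Alternative 1:** This is the route drawn first. Cut C3–C3a and O1–C2 as an aryl–alkyne bond and a C–O bond: Sonogashira coupling of the ortho-iodophenol 2-iodo-5-(3-methylbut-2-enyloxy)-3-(tert-butyldimethylsilyloxy)phenol A1 with the arylacetylene 5-ethynyl-2,2-dimethyl-7-(tert-butyldimethylsilyloxy)-3,4-dihydro-2H-chromene A2, 5-endo-dig closure to the 6-prenyloxybenzofuran A3, then Claisen rearrangement from O6. It leaves three regiochemical decisions to reagent control: iodination of a phloroglucinol ether at one of three activated carbons, three different substituents on the three oxygens of ring A, and a Claisen shift from O6 in which C5 and C7 are both open. The thermal shift would also be run on the fully assembled, most valuable intermediate. The chosen plan removes all three decisions by symmetry and by the O1 tether.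

**Alternative 2:** Cut ring C completely (Danheiser benzannulation). The cyclobutenone 3-[4,6-bis(tert-butyldimethylsilyloxy)-7-(2-methylbut-3-en-2-yl)-1-benzofuran-2-yl]-4-(3-methylbut-2-enyl)cyclobut-2-en-1-one A4 would be heated with (triisopropylsilyloxy)ethyne A5. Four-electron ring opening, [2+2] capture, a second ring opening and six-electron closure would build the resorcinol ring with the prenyl and benzofuranyl groups placed by construction; acid would then close ring D. This settles ring C in one strain-driven operation, but it leaves the harder ring A problem untouched, since A4 must already contain the C7 group. It also needs the labile ynol ether A5 and a ketene-derived cyclobutenone, and it closes the chroman with acid in the presence of the 1,1-dimethylallyl group. It is longer than the chosen plan.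

**Alternative 3:** Cut the bond from C7 to the quaternary carbon by umpolung. Barbier-type addition of prenyl bromide and indium metal to the C7 carbonyl of the quinone 6-(allyloxy)-2-[2,2-dimethyl-7-(triisopropylsilyloxy)-3,4-dihydro-2H-chromen-5-yl]-1-benzofuran-4,7-dione A6 (γ-attack; C4=O is deactivated as a doubly vinylogous ester) would give the quinol A7, and reductive aromatisation (Zn, AcOH) would remove the C7 hydroxyl. The C–C bond is formed regiospecifically, but the route pays a redox detour from phenol to quinone to quinol and back. The quinol A7 is also set up for allyl migration, retro-allylation and radical loss of the tertiary allyl group during reduction, and O6 needs its own protecting group. The sigmatropic plan reaches the same regiochemical certainty without changing the oxidation level of ring A.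

Key step: step 11

Remark: the C=N geometry of 17 is written as E; both isomers give the same ene-hydroxylamine 18, and the transient stereocentres of 5 and 20 (racemic) and the imine geometry of 19 do not survive into achiral 22.

## Route

Step 1
Reactants: 1 benzene-1,3,5-triol (phloroglucinol)
Product: 2 3,5-bis(tert-butyldimethylsilyloxy)phenol
Conditions: TBSCl (2.0 equiv), imidazole, DMF, 0 °C to rt
Reagents that add atoms: tert-butyldimethylsilyl chloride (TBSCl), CC(C)(C)[Si](C)(C)Cl
Why: O-silylation of a threefold-symmetric triol under stoichiometric control should give the bis-ether as the main fraction, with the mono- and tris-ethers separable and recyclable; the aryl silyl ethers are inert to heat, amide bases and acylating agents and leave only with fluoride.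

Step 2
Reactants: 2 3,5-bis(tert-butyldimethylsilyloxy)phenol; 3 3-methylbut-2-en-1-ol
Product: 4 1-(3-methylbut-2-enyloxy)-3,5-bis(tert-butyldimethylsilyloxy)benzene
Conditions: PPh3, DIAD, THF, 0 °C to rt
Reagents that add atoms: none
Why: Mitsunobu etherification of a phenol by a primary allylic alcohol proceeds by SN2 at the CH2 carbon and is neutral, so the base-labile aryl silyl ethers are not put at risk as they would be in a carbonate alkylation.

Step 3
Reactants: 4 1-(3-methylbut-2-enyloxy)-3,5-bis(tert-butyldimethylsilyloxy)benzene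
Product: 6 2-(2-methylbut-3-en-2-yl)-3,5-bis(tert-butyldimethylsilyloxy)phenol, via ortho-dienone 5 (not isolated)
Conditions: PhNEt2, 185 °C, sealed tube, argon
Reagents that add atoms: none
Why: Aromatic Claisen rearrangement; the mirror plane of 4 makes both ortho carbons identical, so a single ortho product should form after tautomerisation of 5, with the quaternary carbon next to the only free phenol, the future O1. The amine solvent suppresses acid-induced cyclisation of the product.

Step 4
Reactants: 7 ethyl (E)-N-(2,4,6-trimethylphenylsulfonyloxy)ethanimidate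
Product: 8 O-(2,4,6-trimethylphenylsulfonyl)hydroxylamine (MSH)
Conditions: 70% aq. HClO4, 1,4-dioxane, 0 °C; then ice-water; used at once
Reagents that add atoms: none
Why: Acid hydrolysis of the hydroximate (imidate) C=N bond releases the electrophilic aminating agent; this is the standard preparation, and the product is not stored.

Step 5
Reactants: 6 2-(2-methylbut-3-en-2-yl)-3,5-bis(tert-butyldimethylsilyloxy)phenol; 8 O-(2,4,6-trimethylphenylsulfonyl)hydroxylamine
Product: 9 O-[2-(2-methylbut-3-en-2-yl)-3,5-bis(tert-butyldimethylsilyloxy)phenyl]hydroxylamine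
Conditions: KN(SiMe3)2, THF, −78 °C; then 8 in CH2Cl2, −78 to 0 °C
Reagents that add atoms: none
Why: Electrophilic amination of a phenoxide at oxygen (substitution at nitrogen with sulfonate as leaving group); the transferred NH2 unit is small enough to reach the oxygen beside the quaternary group, and a non-nucleophilic amide base avoids attack on silicon.

Step 6
Reactants: 10 1-(3,5-dihydroxyphenyl)ethanone
Product: 11 1-[3-hydroxy-5-(triisopropylsilyloxy)phenyl]ethanone
Conditions: TIPSCl (1.0 equiv), imidazole, DMF, 0 °C to rt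
Reagents that add atoms: triisopropylsilyl chloride (TIPSCl), CC(C)[Si](Cl)(C(C)C)C(C)C
Why: Mono-silylation of a twofold-symmetric diol under stoichiometric control, with diol and bis-ether recyclable; the triisopropylsilyl group is chosen for its stability to DBU in step 7 and for its bulk, which helps the regiochemistry of step 8.

Step 7
Reactants: 11 1-[3-hydroxy-5-(triisopropylsilyloxy)phenyl]ethanone; 12 3-chloro-3-methylbut-1-yne
Product: 13 1-[3-(2-methylbut-3-yn-2-yloxy)-5-(triisopropylsilyloxy)phenyl]ethanone
Conditions: CuCl2·2H2O (1 mol %), DBU, MeCN, 0 °C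
Reagents that add atoms: none
Why: Copper-catalysed propargylic substitution of a tertiary propargyl chloride by a phenoxide (through a copper acetylide) forms the hindered aryl 1,1-dimethylpropargyl ether at low temperature, where plain SN2 alkylation would fail.

Step 8
Reactants: 13 1-[3-(2-methylbut-3-yn-2-yloxy)-5-(triisopropylsilyloxy)phenyl]ethanone
Product: 15 1-[2,2-dimethyl-7-(triisopropylsilyloxy)-2H-chromen-5-yl]ethanone, via ortho-allenylphenol 14 (not isolated)
Conditions: o-xylene, 140 °C
Reagents that add atoms: none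
Why: Propargyl Claisen rearrangement, enolisation to 14, 1,5-hydrogen shift and oxa-6π electrocyclisation give the 2H-chromene. The acetyl acceptor meta to the ether oxygen directs the shift toward the carbon next to it, and the bulky silyloxy donor directs it away from the carbon between the two oxygens, so both effects favour the required C4a'.

Step 9
Reactants: 15 1-[2,2-dimethyl-7-(triisopropylsilyloxy)-2H-chromen-5-yl]ethanone
Product: 16 1-[2,2-dimethyl-7-(triisopropylsilyloxy)-3,4-dihydro-2H-chromen-5-yl]ethanone
Conditions: H2 (1 atm), Pd/C, EtOAc, rt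
Reagents that add atoms: none
Why: Heterogeneous hydrogenation of the styrenic C3'=C4' bond; the aryl ketone and the silyl ether are untouched when the uptake is stopped at one equivalent. This is done before the 1,1-dimethylallyl group enters the molecule.

Step 10
Reactants: 9 O-[2-(2-methylbut-3-en-2-yl)-3,5-bis(tert-butyldimethylsilyloxy)phenyl]hydroxylamine; 16 1-[2,2-dimethyl-7-(triisopropylsilyloxy)-3,4-dihydro-2H-chromen-5-yl]ethanone
Product: 17 (E)-1-[2,2-dimethyl-7-(triisopropylsilyloxy)-3,4-dihydro-2H-chromen-5-yl]ethanone O-[2-(2-methylbut-3-en-2-yl)-3,5-bis(tert-butyldimethylsilyloxy)phenyl]oxime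
Conditions: PPTS (cat.), 4 Å molecular sieves, EtOH, 40 °C
Reagents that add atoms: none
Why: Acid-catalysed condensation of an alkoxyamine with a ketone (oxime ether formation), driven by removal of water; the mild buffer spares the silyl ethers and the alkene, and the C=N geometry is of no consequence.

Step 11
Reactants: 17 (E)-1-[2,2-dimethyl-7-(triisopropylsilyloxy)-3,4-dihydro-2H-chromen-5-yl]ethanone O-[2-(2-methylbut-3-en-2-yl)-3,5-bis(tert-butyldimethylsilyloxy)phenyl]oxime
Product: 21 4,6-bis(tert-butyldimethylsilyloxy)-2-[2,2-dimethyl-7-(triisopropylsilyloxy)-3,4-dihydro-2H-chromen-5-yl]-7-(2-methylbut-3-en-2-yl)-1-benzofuran, via N-trifluoroacetyl ene-hydroxylamine 18 (not isolated), via ortho-hydroxybenzyl N-acylimine 19 (not isolated), via 2-amido-2,3-dihydrobenzofuran 20 (not isolated)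
Conditions: CF3CO2Tf (TFAT), DMAP, CH2Cl2, 0 °C to rt
Reagents that add atoms: none
Why: N-Trifluoroacetylation of the oxime nitrogen and loss of a methyl proton to DMAP give 18, whose CH2=C–N–O–C7a=C3a array undergoes a [3,3] sigmatropic shift that breaks the weak N–O bond and forms C3–C3a; rearomatisation gives phenol 19. O1 then adds to the N-acylimine carbon (5-exo-trig closure of ring B) to give aminal 20, and loss of trifluoroacetamide under the buffered acid gives the aromatic furan. The closest known reaction type is the acylation-triggered rearrangement of O-aryl ketoxime ethers to 2-arylbenzofurans, the oxygen analogue of the Fischer indole synthesis. No stereocentre is set: C2 of 20 forms racemic and is destroyed by the elimination. The selectivity required is between the two carbons ortho to O1, and the substrate secures it, since C7 already carries the quaternary group from step 3 and only C3a has a hydrogen and is sterically open. C5, the most nucleophilic carbon of ring A, is out of reach of the six-membered transition state, which is the reason for preferring a tethered shift to any intermolecular alkylation. Low temperature, the amine buffer and the absence of free protic acid protect the 1,1-dimethylallyl group and the three silyl ethers, and the electron-rich aryloxy group should accelerate the shift.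

Step 12
Reactants: 21 4,6-bis(tert-butyldimethylsilyloxy)-2-[2,2-dimethyl-7-(triisopropylsilyloxy)-3,4-dihydro-2H-chromen-5-yl]-7-(2-methylbut-3-en-2-yl)-1-benzofuran
Product: 22 2-(7-hydroxy-2,2-dimethyl-3,4-dihydro-2H-chromen-5-yl)-7-(2-methylbut-3-en-2-yl)-1-benzofuran-4,6-diol (target, CNP0300714.0)
Conditions: Bu4NF, AcOH, THF, 0 °C to rt, argon
Reagents that add atoms: none
Why: Fluoride-induced cleavage of the three aryl silyl ethers; acetic acid buffers the phenoxides so that the electron-rich triphenol is not exposed to base and air, and neither acid nor hydrogen touches the 1,1-dimethylallyl group.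

## Compound list

1 | benzene-1,3,5-triol (phloroglucinol) | Oc1cc(O)cc(O)c1 | starting material
2 | 3,5-bis(tert-butyldimethylsilyloxy)phenol | Oc1cc(O[Si](C)(C)C(C)(C)C)cc(O[Si](C)(C)C(C)(C)C)c1 | intermediate
3 | 3-methylbut-2-en-1-ol | CC(C)=CCO | starting material
4 | 1-(3-methylbut-2-enyloxy)-3,5-bis(tert-butyldimethylsilyloxy)benzene | CC(C)=CCOc1cc(O[Si](C)(C)C(C)(C)C)cc(O[Si](C)(C)C(C)(C)C)c1 | intermediate
5 | 6-(2-methylbut-3-en-2-yl)-3,5-bis(tert-butyldimethylsilyloxy)cyclohexa-2,4-dien-1-one (racemic) | C=CC(C)(C)C1C(=O)C=C(O[Si](C)(C)C(C)(C)C)C=C1O[Si](C)(C)C(C)(C)C | intermediate (not isolated)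
6 | 2-(2-methylbut-3-en-2-yl)-3,5-bis(tert-butyldimethylsilyloxy)phenol | C=CC(C)(C)c1c(O)cc(O[Si](C)(C)C(C)(C)C)cc1O[Si](C)(C)C(C)(C)C | intermediate
7 | ethyl (E)-N-(2,4,6-trimethylphenylsulfonyloxy)ethanimidate | CCO/C(C)=N/OS(=O)(=O)c1c(C)cc(C)cc1C | starting material
8 | O-(2,4,6-trimethylphenylsulfonyl)hydroxylamine (MSH) | NOS(=O)(=O)c1c(C)cc(C)cc1C | intermediate
9 | O-[2-(2-methylbut-3-en-2-yl)-3,5-bis(tert-butyldimethylsilyloxy)phenyl]hydroxylamine | C=CC(C)(C)c1c(ON)cc(O[Si](C)(C)C(C)(C)C)cc1O[Si](C)(C)C(C)(C)C | intermediate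
10 | 1-(3,5-dihydroxyphenyl)ethanone | CC(=O)c1cc(O)cc(O)c1 | starting material
11 | 1-[3-hydroxy-5-(triisopropylsilyloxy)phenyl]ethanone | CC(=O)c1cc(O)cc(O[Si](C(C)C)(C(C)C)C(C)C)c1 | intermediate
12 | 3-chloro-3-methylbut-1-yne | C#CC(C)(C)Cl | starting material
13 | 1-[3-(2-methylbut-3-yn-2-yloxy)-5-(triisopropylsilyloxy)phenyl]ethanone | CC(=O)c1cc(OC(C)(C)C#C)cc(O[Si](C(C)C)(C(C)C)C(C)C)c1 | intermediate
14 | 1-[3-hydroxy-2-(3-methylbuta-1,2-dien-1-yl)-5-(triisopropylsilyloxy)phenyl]ethanone | CC(=O)c1cc(O[Si](C(C)C)(C(C)C)C(C)C)cc(O)c1C=C=C(C)C | intermediate (not isolated)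
15 | 1-[2,2-dimethyl-7-(triisopropylsilyloxy)-2H-chromen-5-yl]ethanone | CC(=O)c1cc(O[Si](C(C)C)(C(C)C)C(C)C)cc2c1C=CC(C)(C)O2 | intermediate
16 | 1-[2,2-dimethyl-7-(triisopropylsilyloxy)-3,4-dihydro-2H-chromen-5-yl]ethanone | CC(=O)c1cc(O[Si](C(C)C)(C(C)C)C(C)C)cc2c1CCC(C)(C)O2 | intermediate
17 | (E)-1-[2,2-dimethyl-7-(triisopropylsilyloxy)-3,4-dihydro-2H-chromen-5-yl]ethanone O-[2-(2-methylbut-3-en-2-yl)-3,5-bis(tert-butyldimethylsilyloxy)phenyl]oxime | C/C(=N\Oc1cc(O[Si](C)(C)C(C)(C)C)cc(O[Si](C)(C)C(C)(C)C)c1C(C)(C)C=C)c1cc(O[Si](C(C)C)(C(C)C)C(C)C)cc2c1CCC(C)(C)O2 | intermediate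
18 | N-[2-(2-methylbut-3-en-2-yl)-3,5-bis(tert-butyldimethylsilyloxy)phenoxy]-N-{1-[2,2-dimethyl-7-(triisopropylsilyloxy)-3,4-dihydro-2H-chromen-5-yl]ethenyl}-2,2,2-trifluoroacetamide | C=C(N(Oc1cc(O[Si](C)(C)C(C)(C)C)cc(O[Si](C)(C)C(C)(C)C)c1C(C)(C)C=C)C(=O)C(F)(F)F)c1cc(O[Si](C(C)C)(C(C)C)C(C)C)cc2c1CCC(C)(C)O2 | intermediate (not isolated)
19 | N-{2-[2-hydroxy-3-(2-methylbut-3-en-2-yl)-4,6-bis(tert-butyldimethylsilyloxy)phenyl]-1-[2,2-dimethyl-7-(triisopropylsilyloxy)-3,4-dihydro-2H-chromen-5-yl]ethylidene}-2,2,2-trifluoroacetamide (imine geometry undefined) | O=C(N=C(Cc1c(O)c(C(C)(C)C=C)c(O[Si](C)(C)C(C)(C)C)cc1O[Si](C)(C)C(C)(C)C)c1cc(O[Si](C(C)C)(C(C)C)C(C)C)cc2c1CCC(C)(C)O2)C(F)(F)F | intermediate (not isolated)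
20 | N-{4,6-bis(tert-butyldimethylsilyloxy)-2-[2,2-dimethyl-7-(triisopropylsilyloxy)-3,4-dihydro-2H-chromen-5-yl]-7-(2-methylbut-3-en-2-yl)-2,3-dihydro-1-benzofuran-2-yl}-2,2,2-trifluoroacetamide (racemic) | O=C(NC1(c2cc(O[Si](C(C)C)(C(C)C)C(C)C)cc3c2CCC(C)(C)O3)Cc2c(O1)c(C(C)(C)C=C)c(O[Si](C)(C)C(C)(C)C)cc2O[Si](C)(C)C(C)(C)C)C(F)(F)F | intermediate (not isolated)
21 | 4,6-bis(tert-butyldimethylsilyloxy)-2-[2,2-dimethyl-7-(triisopropylsilyloxy)-3,4-dihydro-2H-chromen-5-yl]-7-(2-methylbut-3-en-2-yl)-1-benzofuran | C=CC(C)(C)c1c(O[Si](C)(C)C(C)(C)C)cc(O[Si](C)(C)C(C)(C)C)c2cc(-c3cc(O[Si](C(C)C)(C(C)C)C(C)C)cc4c3CCC(C)(C)O4)oc12 | intermediate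
22 | 2-(7-hydroxy-2,2-dimethyl-3,4-dihydro-2H-chromen-5-yl)-7-(2-methylbut-3-en-2-yl)-1-benzofuran-4,6-diol | C=CC(C)(C)c1c(O)cc(O)c2cc(-c3cc(O)cc4c3CCC(C)(C)O4)oc12 | target

## Step count and least certain steps

Total step count: 12 (including the preparation of aminating agent 8). Longest linear sequence: 7 steps (1, 2, 3, 5, 10, 11, 12; the chroman branch 6, 7, 8, 9, 10, 11, 12 is equally long).

**Step 11 (key step).** The most likely failures are heterolysis of the N–O bond of the very electron-rich aryloxy unit before the concerted shift, trifluoroacetylation at the nucleophilic C3 or C5 once the benzofuran has formed, and incomplete loss of trifluoroacetamide from the aminal. Fallback, from 6 and 16 back to 21 by aryl–alkyne coupling instead of the tethered shift: 6 is iodinated at its only free ortho carbon (N-iodosuccinimide, CH2Cl2, −40 °C; the ring is far more nucleophilic than the monosubstituted alkene) to give 2-iodo-6-(2-methylbut-3-en-2-yl)-3,5-bis(tert-butyldimethylsilyloxy)phenol F1. 16 is converted in one flask (LiN(iPr)2, ClP(O)(OEt)2, THF, −78 °C, then excess LiN(iPr)2) through diethyl 1-[2,2-dimethyl-7-(triisopropylsilyloxy)-3,4-dihydro-2H-chromen-5-yl]ethenyl phosphate F2 into 5-ethynyl-2,2-dimethyl-7-(triisopropylsilyloxy)-3,4-dihydro-2H-chromene F3. Sonogashira coupling of F1 with F3 (Pd(PPh3)2Cl2, CuI, Et3N, DMF, 60 °C) gives 2-{[2,2-dimethyl-7-(triisopropylsilyloxy)-3,4-dihydro-2H-chromen-5-yl]ethynyl}-6-(2-methylbut-3-en-2-yl)-3,5-bis(tert-butyldimethylsilyloxy)phenol F4, which should close 5-endo-dig in the same flask to 21.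

**Step 5.** Nitrogen transfer to the oxygen beside a quaternary carbon may be slow, amination at the ring carbons of the phloroglucinol-type phenoxide may compete, and the electron-rich aryloxyamine may lose its N–O bond on handling. Fallback, from 6 back to 9 by C–O cross-coupling instead of electrophilic amination: 6 is converted (Tf2O, pyridine, CH2Cl2, 0 °C) into 2-(2-methylbut-3-en-2-yl)-3,5-bis(tert-butyldimethylsilyloxy)phenyl trifluoromethanesulfonate F5. Palladium-catalysed coupling with ethyl N-hydroxyacetimidate ([Pd(allyl)Cl]2, tBuBrettPhos, Cs2CO3, toluene, 65 °C) gives ethyl (E)-N-[2-(2-methylbut-3-en-2-yl)-3,5-bis(tert-butyldimethylsilyloxy)phenoxy]ethanimidate F6, and brief acidolysis (aq. HClO4, 1,4-dioxane, 0 °C) releases 9. The ortho quaternary group makes this coupling demanding, which is why it is the reserve and not the first choice.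

**Step 3.** A further Cope shift of dienone 5 to the para carbon, thermal cycloisomerisation of the ortho-(1,1-dimethylallyl)phenol, or silyl transfer between phenol and silyl ether at 185 °C may erode the ortho product. Fallback, from 2 back to 6 by electrophilic substitution and semi-hydrogenation instead of a sigmatropic shift (Nicholas reaction): 2-methylbut-3-yn-2-ol and Co2(CO)8 give hexacarbonyl(2-methylbut-3-yn-2-ol)dicobalt F7. BF3·OEt2 (CH2Cl2, −40 °C) ionises it, and the cobalt-stabilised tertiary cation should alkylate 2 at a carbon between OH and one silyloxy group (the carbon between the two silyloxy groups is shielded), giving the hexacarbonyldicobalt complex of 2-(2-methylbut-3-yn-2-yl)-3,5-bis(tert-butyldimethylsilyloxy)phenol F8. Decomplexation with Me3NO gives 2-(2-methylbut-3-yn-2-yl)-3,5-bis(tert-butyldimethylsilyloxy)phenol F9, and semi-hydrogenation (H2, Pb-poisoned Pd/CaCO3, quinoline) gives 6.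

**Step 8.** The [3,3] shift may go partly to the carbon between the two oxygens, giving the regioisomeric chromene by poor site selectivity. Fallback, from 10 back to 16 by ketone-directed C–H alkylation instead of a sigmatropic shift (Murai reaction; both carbons ortho to the acetyl group are equivalent): 10 is protected (MOMCl, iPr2NEt, CH2Cl2) as 1-[3,5-bis(methoxymethoxy)phenyl]ethanone F10. Ruthenium-catalysed anti-Markovnikov addition of the ortho C–H bond to 2-methylbut-3-en-2-ol (RuH2(CO)(PPh3)3, toluene, 135 °C) gives 1-[2-(3-hydroxy-3-methylbutyl)-3,5-bis(methoxymethoxy)phenyl]ethanone F11. Acid (TsOH, MeOH, 60 °C, then toluene, 80 °C) removes both acetals and closes ring D through the tertiary cation onto the only adjacent phenol, giving 1-(7-hydroxy-2,2-dimethyl-3,4-dihydro-2H-chromen-5-yl)ethanone F12. Silylation (TIPSCl, imidazole, DMF) gives 16.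

## Further compounds

F1 | step 11 | 2-iodo-6-(2-methylbut-3-en-2-yl)-3,5-bis(tert-butyldimethylsilyloxy)phenol | C=CC(C)(C)c1c(O)c(I)c(O[Si](C)(C)C(C)(C)C)cc1O[Si](C)(C)C(C)(C)C
F2 | step 11 | diethyl 1-[2,2-dimethyl-7-(triisopropylsilyloxy)-3,4-dihydro-2H-chromen-5-yl]ethenyl phosphate | C=C(OP(=O)(OCC)OCC)c1cc(O[Si](C(C)C)(C(C)C)C(C)C)cc2c1CCC(C)(C)O2
F3 | step 11 | 5-ethynyl-2,2-dimethyl-7-(triisopropylsilyloxy)-3,4-dihydro-2H-chromene | C#Cc1cc(O[Si](C(C)C)(C(C)C)C(C)C)cc2c1CCC(C)(C)O2
F4 | step 11 | 2-{[2,2-dimethyl-7-(triisopropylsilyloxy)-3,4-dihydro-2H-chromen-5-yl]ethynyl}-6-(2-methylbut-3-en-2-yl)-3,5-bis(tert-butyldimethylsilyloxy)phenol | C=CC(C)(C)c1c(O)c(C#Cc2cc(O[Si](C(C)C)(C(C)C)C(C)C)cc3c2CCC(C)(C)O3)c(O[Si](C)(C)C(C)(C)C)cc1O[Si](C)(C)C(C)(C)C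
F5 | step 5 | 2-(2-methylbut-3-en-2-yl)-3,5-bis(tert-butyldimethylsilyloxy)phenyl trifluoromethanesulfonate | C=CC(C)(C)c1c(OS(=O)(=O)C(F)(F)F)cc(O[Si](C)(C)C(C)(C)C)cc1O[Si](C)(C)C(C)(C)C
F6 | step 5 | ethyl (E)-N-[2-(2-methylbut-3-en-2-yl)-3,5-bis(tert-butyldimethylsilyloxy)phenoxy]ethanimidate | CCO/C(C)=N/Oc1cc(O[Si](C)(C)C(C)(C)C)cc(O[Si](C)(C)C(C)(C)C)c1C(C)(C)C=C
F7 | step 3 | hexacarbonyl(2-methylbut-3-yn-2-ol)dicobalt | CC(C)(O)C#C.[Co].[Co].[C-]#[O+].[C-]#[O+].[C-]#[O+].[C-]#[O+].[C-]#[O+].[C-]#[O+]
F8 | step 3 | hexacarbonyldicobalt complex of 2-(2-methylbut-3-yn-2-yl)-3,5-bis(tert-butyldimethylsilyloxy)phenol | C#CC(C)(C)c1c(O)cc(O[Si](C)(C)C(C)(C)C)cc1O[Si](C)(C)C(C)(C)C.[Co].[Co].[C-]#[O+].[C-]#[O+].[C-]#[O+].[C-]#[O+].[C-]#[O+].[C-]#[O+]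
F9 | step 3 | 2-(2-methylbut-3-yn-2-yl)-3,5-bis(tert-butyldimethylsilyloxy)phenol | C#CC(C)(C)c1c(O)cc(O[Si](C)(C)C(C)(C)C)cc1O[Si](C)(C)C(C)(C)C
F10 | step 8 | 1-[3,5-bis(methoxymethoxy)phenyl]ethanone | CC(=O)c1cc(OCOC)cc(OCOC)c1
F11 | step 8 | 1-[2-(3-hydroxy-3-methylbutyl)-3,5-bis(methoxymethoxy)phenyl]ethanone | CC(=O)c1cc(OCOC)cc(OCOC)c1CCC(C)(C)O
F12 | step 8 | 1-(7-hydroxy-2,2-dimethyl-3,4-dihydro-2H-chromen-5-yl)ethanone | CC(=O)c1cc(O)cc2c1CCC(C)(C)O2
A1 | alternative 1 | 2-iodo-5-(3-methylbut-2-enyloxy)-3-(tert-butyldimethylsilyloxy)phenol | Oc1cc(OCC=C(C)C)cc(O[Si](C)(C)C(C)(C)C)c1I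
A2 | alternative 1 | 5-ethynyl-2,2-dimethyl-7-(tert-butyldimethylsilyloxy)-3,4-dihydro-2H-chromene | C#Cc1cc(O[Si](C)(C)C(C)(C)C)cc2c1CCC(C)(C)O2
A3 | alternative 1 | 4-(tert-butyldimethylsilyloxy)-2-[7-(tert-butyldimethylsilyloxy)-2,2-dimethyl-3,4-dihydro-2H-chromen-5-yl]-6-(3-methylbut-2-enyloxy)-1-benzofuran | CC(C)=CCOc1cc(O[Si](C)(C)C(C)(C)C)c2cc(-c3cc(O[Si](C)(C)C(C)(C)C)cc4c3CCC(C)(C)O4)oc2c1
A4 | alternative 2 | 3-[4,6-bis(tert-butyldimethylsilyloxy)-7-(2-methylbut-3-en-2-yl)-1-benzofuran-2-yl]-4-(3-methylbut-2-enyl)cyclobut-2-en-1-one (racemic) | O=C1C=C(c2cc3c(O[Si](C)(C)C(C)(C)C)cc(O[Si](C)(C)C(C)(C)C)c(C(C)(C)C=C)c3o2)C1CC=C(C)C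
A5 | alternative 2 | (triisopropylsilyloxy)ethyne | C#CO[Si](C(C)C)(C(C)C)C(C)C
A6 | alternative 3 | 6-(allyloxy)-2-[2,2-dimethyl-7-(triisopropylsilyloxy)-3,4-dihydro-2H-chromen-5-yl]-1-benzofuran-4,7-dione | C=CCOC1=CC(=O)c2cc(-c3cc(O[Si](C(C)C)(C(C)C)C(C)C)cc4c3CCC(C)(C)O4)oc2C1=O
A7 | alternative 3 | 6-(allyloxy)-7-hydroxy-7-(2-methylbut-3-en-2-yl)-2-[2,2-dimethyl-7-(triisopropylsilyloxy)-3,4-dihydro-2H-chromen-5-yl]-1-benzofuran-4(7H)-one (racemic) | C=CCOC1=CC(=O)c2cc(-c3cc(O[Si](C(C)C)(C(C)C)C(C)C)cc4c3CCC(C)(C)O4)oc2C1(O)C(C)(C)C=C
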